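**Retrosynthetic overview**
1. The target is a trans-3,4-disubstituted γ-butyrolactone (ring atoms O1, C2=O, C3, C4, C5H2). The carbinol carbon C7 sits on C3 and the benzylic C7'H2 sits on C4. The last step removes three silyl ethers.
2. The C7'-aryl bond comes from a nickel-catalysed cross-electrophile coupling of a 4-(iodomethyl)lactone with silylated 4-iodo-2-methoxyphenol.
3. The C4-C5 bond closes the only ring made in the route (both arenes are bought). It forms by iodine atom transfer 5-exo-trig cyclisation of an acyclic iodomethyl ester, in which the O1-CH2 radical adds to the C4=C7' vinyl group.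
4. Enabling feature: C5 is an unsubstituted CH2 bonded only to O1 and C4, and C4 carries the exocyclic carbon C7'. The chain C5-O1-C2-C3-C4 therefore ends in an exo alkene directly next to the C3 stereocentre.
5. The C3-C7 bond and both of its stereocentres come from an Evans syn aldol of the N-crotonoyl oxazolidinone dienolate with O-silylated vanillin. C5 is supplied by chloromethyl chlorosulfate.

Key step: step 8

Remark: Ar = 3-methoxy-4-(triisopropylsilyloxy)phenyl, TIPS = triisopropylsilyl, TES = triethylsilyl. Vanillin, the oxazolidinone, crotonoyl chloride and 4-iodo-2-methoxyphenol are taken as purchasable.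

**Step 1**
Reactants: 1 vanillin (4-hydroxy-3-methoxybenzaldehyde)
Product: 2 3-methoxy-4-(triisopropylsilyloxy)benzaldehyde
Conditions: TIPSCl, imidazole, DMF, rt
Reagents that add atoms: triisopropylsilyl chloride, CC(C)[Si](Cl)(C(C)C)C(C)C
Why: Imidazole-promoted silylation of the only OH group; the bulky aryl TIPS ether is chosen because it should survive the basic peroxide of step 4 and still be cleaved by fluoride at the end.

**Step 2**
Reactants: 3 (S)-4-benzyl-1,3-oxazolidin-2-one; 4 (E)-but-2-enoyl chloride
Product: 6 (S)-4-benzyl-3-[(E)-but-2-enoyl]-1,3-oxazolidin-2-one, via lithium oxazolidinide 5 (not isolated)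
Conditions: n-BuLi, THF, -78 °C; then 4, -78 to 0 °C
Reagents that add atoms: none
Why: N-acylation of the lithiated oxazolidinone with an acid chloride is the usual entry to Evans imides; no stereocentre is formed and the one in 3 is untouched.

**Step 3**
Reactants: 6 (S)-4-benzyl-3-[(E)-but-2-enoyl]-1,3-oxazolidin-2-one; 2 3-methoxy-4-(triisopropylsilyloxy)benzaldehyde
Product: 9 (S)-4-benzyl-3-[(2S)-2-{(S)-hydroxy(Ar)methyl}but-3-enoyl]-1,3-oxazolidin-2-one, via boron dienolate 7 (not isolated), via boron aldolate 8 (not isolated)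
Conditions: Bu2BOTf, Et3N, CH2Cl2, -78 to 0 °C; 2, -78 to 0 °C; then pH 7 buffer, MeOH, 30% H2O2, 0 °C
Reagents that add atoms: none
Why: Evans syn aldol: soft enolisation removes a γ-proton of the crotonoyl imide to give the (Z)-boron dienolate 7, which reacts at its α-carbon through a closed Zimmerman-Traxler chair on the face away from the auxiliary benzyl group, so C3 (S) and C7 (S) are set together and the vinyl group C4=C7' ends up out of conjugation.

**Step 4**
Reactants: 9 aldol imide
Product: 11 (2S)-2-{(S)-hydroxy(Ar)methyl}but-3-enoic acid, via peroxy acid 10 (not isolated)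
Conditions: LiOH, 30% H2O2, THF/H2O 4:1, 0 °C; then aq Na2SO3; 1 M HCl to pH 4, 0 °C
Reagents that add atoms: hydrogen peroxide, OO
Why: Hydroperoxide attacks the exocyclic imide carbonyl selectively (standard LiOOH cleavage of Evans imides), sulfite reduces the peracid 10, and the short time at 0 °C should spare the aryl TIPS ether and the C3 and C7 centres.

**Step 5**
Reactants: 11 hydroxy acid
Product: 13 (2S)-2-{(S)-(Ar)(triethylsilyloxy)methyl}but-3-enoic acid, via bis-silylated ester 12 (not isolated)
Conditions: TESCl (2.5 equiv), imidazole, DMF, 0 °C to rt; then H2O, THF, rt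
Reagents that add atoms: triethylsilyl chloride, CC[Si](Cl)(CC)CC
Why: Both OH groups are silylated and the far more labile silyl ester is then hydrolysed selectively; the TES ether blocks retro-aldol cleavage, stops the C7 oxygen from attacking the halomethyl ester to come, and adds bulk next to C3.

**Step 6**
Reactants: 13 TES-protected acid
Product: 14 chloromethyl (2S)-2-{(S)-(Ar)(triethylsilyloxy)methyl}but-3-enoate
Conditions: ClCH2OSO2Cl, NaHCO3, Bu4NHSO4 (10 mol %), CH2Cl2/H2O 1:1, 0 °C to rt
Reagents that add atoms: chloromethyl chlorosulfate, ClCOS(=O)(=O)Cl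
Why: Phase-transfer O-alkylation of the carboxylate with chloromethyl chlorosulfate is the standard preparation of chloromethyl esters, because chlorosulfate leaves faster than chloride; it places C5 on O1 under near-neutral conditions.

**Step 7**
Reactants: 14 chloromethyl ester
Product: 15 iodomethyl (2S)-2-{(S)-(Ar)(triethylsilyloxy)methyl}but-3-enoate
Conditions: NaI, acetone, rt, dark
Reagents that add atoms: sodium iodide, [Na+].[I-]
Why: Finkelstein reaction driven by precipitation of NaCl, routine for converting chloromethyl into iodomethyl esters; the weak C-I bond is what makes chain transfer in step 8 fast.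

**Step 8**
Reactants: 15 iodomethyl ester
Product: 18 (3S,4R)-4-(iodomethyl)-3-{(S)-(Ar)(triethylsilyloxy)methyl}oxolan-2-one, via acyloxymethyl radical 16 (not isolated), via cyclised primary radical 17 (not isolated)
Conditions: dilauroyl peroxide (5 mol % every hour, 25 mol % in all), degassed PhH, 0.01 M, 80 °C
Reagents that add atoms: none
Why: Proposed new method: undecyl radicals from the peroxide take iodine from 15 to give the O1-stabilised acyloxymethyl radical 16, its carbon C5 adds to the inner vinyl carbon C4, and the primary radical 17 takes iodine from another molecule of 15, so the whole step is a chain isomerisation without any reductant. The closest known reaction types are the iodine atom transfer cyclisation of allyl iodoacetates to 4-(iodomethyl)butyrolactones, which closes the same ring across an ester tether, and the intermolecular addition of acyloxymethyl radicals made from iodomethyl esters; what is new is that the radical sits on the alkoxy carbon of the tether, so the lactone closes at C4-C5. The one ring formed, the γ-butyrolactone, closes in the 5-exo-trig mode with C5, O1, C2, C3 and C4 inside and C7' outside. The one new stereocentre, C4, is controlled by C3: in the chair-like transition state of 5-hexenyl-type closures the large CH(OTES)Ar group takes a pseudo-equatorial place and C7' ends up trans to it, which is 4R. The step needs exo over endo closure, secured by the unsubstituted vinyl group, and closure over intermolecular addition, 1,5-hydrogen shift from C7-H and attack of 17 on the nearby arene, secured by the 0.01 M dilution, by the polarity mismatch of a nucleophilic radical toward a hydridic C-H and an electron-rich ring, and by fast iodine transfer to 17. The known handicap of ester tethers, that only the minor E rotamer can close, is met by heat and by the degenerate iodine exchange, which returns unclosed 16 to 15 instead of destroying it.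

**Step 9**
Reactants: 19 4-iodo-2-methoxyphenol
Product: 20 (4-iodo-2-methoxyphenoxy)triisopropylsilane
Conditions: TIPSCl, imidazole, DMF, rt
Reagents that add atoms: triisopropylsilyl chloride, CC(C)[Si](Cl)(C(C)C)C(C)C
Why: Imidazole-promoted silylation of the phenol, as in step 1, removes the acidic proton that would disturb the reductive coupling.

**Step 10**
Reactants: 18 iodomethyl lactone; 20 (4-iodo-2-methoxyphenoxy)triisopropylsilane
Product: 21 (3S,4R)-4-(Ar-methyl)-3-{(S)-(Ar)(triethylsilyloxy)methyl}oxolan-2-one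
Conditions: NiI2 (10 mol %), 4,4'-di-tert-butyl-2,2'-bipyridine (5 mol %), 1,2-bis(diphenylphosphino)benzene (5 mol %), pyridine (10 mol %), Mn powder (2 equiv), DMPU, 60 °C
Reagents that add atoms: none
Why: Nickel-catalysed reductive cross-electrophile coupling of an aryl iodide with a primary alkyl iodide: the aryl iodide adds to zerovalent nickel, 18 enters as its primary radical, and reductive elimination forms the C7'-aryl bond without involving C3, C4 or C7.

**Step 11**
Reactants: 21 fully silylated lactone
Product: 22 (3S,4R)-4-(4-hydroxy-3-methoxybenzyl)-3-[(S)-hydroxy(4-hydroxy-3-methoxyphenyl)methyl]oxolan-2-one (target)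
Conditions: TBAF, AcOH (1:1, 4 equiv each), THF, 0 °C to rt
Reagents that add atoms: none
Why: Fluoride cleaves the two aryl TIPS ethers and the TES ether in one operation, and the acetic acid buffer keeps the phenols protonated so that retro-aldol cleavage, quinone methide formation and C3 epimerisation should be held back.

**Compound list**
1 | vanillin | COc1cc(C=O)ccc1O | starting material
2 | 3-methoxy-4-(triisopropylsilyloxy)benzaldehyde | COc1cc(C=O)ccc1O[Si](C(C)C)(C(C)C)C(C)C | intermediate
3 | (S)-4-benzyl-1,3-oxazolidin-2-one | O=C1OC[C@H](Cc2ccccc2)N1 | starting material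
4 | (E)-but-2-enoyl chloride | C/C=C/C(=O)Cl | starting material
5 | lithium salt of 3 | [Li+].O=C1OC[C@H](Cc2ccccc2)[N-]1 | intermediate
6 | (S)-4-benzyl-3-[(E)-but-2-enoyl]-1,3-oxazolidin-2-one | C/C=C/C(=O)N1C(=O)OC[C@@H]1Cc1ccccc1 | intermediate
7 | (Z)-dibutylboron dienolate of 6 | CCCCB(CCCC)O/C(=C\C=C)N1C(=O)OC[C@@H]1Cc1ccccc1 | intermediate
8 | dibutylboron aldolate of 9 | O=C1OC[C@H](Cc2ccccc2)N1C(=O)[C@@H](C=C)[C@H](OB(CCCC)CCCC)c1ccc(O[Si](C(C)C)(C(C)C)C(C)C)c(OC)c1 | intermediate
9 | (S)-4-benzyl-3-[(2S)-2-{(S)-hydroxy(Ar)methyl}but-3-enoyl]-1,3-oxazolidin-2-one | O=C1OC[C@H](Cc2ccccc2)N1C(=O)[C@@H](C=C)[C@H](O)c1ccc(O[Si](C(C)C)(C(C)C)C(C)C)c(OC)c1 | intermediate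
10 | (2S)-2-{(S)-hydroxy(Ar)methyl}but-3-eneperoxoic acid | OOC(=O)[C@@H](C=C)[C@H](O)c1ccc(O[Si](C(C)C)(C(C)C)C(C)C)c(OC)c1 | intermediate
11 | (2S)-2-{(S)-hydroxy(Ar)methyl}but-3-enoic acid | OC(=O)[C@@H](C=C)[C@H](O)c1ccc(O[Si](C(C)C)(C(C)C)C(C)C)c(OC)c1 | intermediate
12 | triethylsilyl (2S)-2-{(S)-(Ar)(triethylsilyloxy)methyl}but-3-enoate | CC[Si](CC)(CC)OC(=O)[C@@H](C=C)[C@H](O[Si](CC)(CC)CC)c1ccc(O[Si](C(C)C)(C(C)C)C(C)C)c(OC)c1 | intermediate
13 | (2S)-2-{(S)-(Ar)(triethylsilyloxy)methyl}but-3-enoic acid | OC(=O)[C@@H](C=C)[C@H](O[Si](CC)(CC)CC)c1ccc(O[Si](C(C)C)(C(C)C)C(C)C)c(OC)c1 | intermediate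
14 | chloromethyl ester of 13 | ClCOC(=O)[C@@H](C=C)[C@H](O[Si](CC)(CC)CC)c1ccc(O[Si](C(C)C)(C(C)C)C(C)C)c(OC)c1 | intermediate
15 | iodomethyl ester of 13 | ICOC(=O)[C@@H](C=C)[C@H](O[Si](CC)(CC)CC)c1ccc(O[Si](C(C)C)(C(C)C)C(C)C)c(OC)c1 | intermediate
16 | acyloxymethyl radical from 15 | [CH2]OC(=O)[C@@H](C=C)[C@H](O[Si](CC)(CC)CC)c1ccc(O[Si](C(C)C)(C(C)C)C(C)C)c(OC)c1 | intermediate
17 | cyclised (lacton-4-yl)methyl radical | [CH2][C@H]1COC(=O)[C@@H]1[C@H](O[Si](CC)(CC)CC)c1ccc(O[Si](C(C)C)(C(C)C)C(C)C)c(OC)c1 | intermediate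
18 | (3S,4R)-4-(iodomethyl)-3-{(S)-(Ar)(triethylsilyloxy)methyl}oxolan-2-one | IC[C@H]1COC(=O)[C@@H]1[C@H](O[Si](CC)(CC)CC)c1ccc(O[Si](C(C)C)(C(C)C)C(C)C)c(OC)c1 | intermediate
19 | 4-iodo-2-methoxyphenol | COc1cc(I)ccc1O | starting material
20 | (4-iodo-2-methoxyphenoxy)triisopropylsilane | COc1cc(I)ccc1O[Si](C(C)C)(C(C)C)C(C)C | intermediate
21 | (3S,4R)-4-(Ar-methyl)-3-{(S)-(Ar)(triethylsilyloxy)methyl}oxolan-2-one | COc1cc(C[C@H]2COC(=O)[C@@H]2[C@H](O[Si](CC)(CC)CC)c2ccc(O[Si](C(C)C)(C(C)C)C(C)C)c(OC)c2)ccc1O[Si](C(C)C)(C(C)C)C(C)C | intermediate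
22 | (3S,4R)-4-(4-hydroxy-3-methoxybenzyl)-3-[(S)-hydroxy(4-hydroxy-3-methoxyphenyl)methyl]oxolan-2-one | COc1cc(C[C@H]2COC(=O)[C@@H]2[C@H](O)c2ccc(O)c(OC)c2)ccc1O | target

Total step count: 11. Longest linear sequence: 9 (steps 1, 3, 4, 5, 6, 7, 8, 10, 11).

**Steps most likely to fail**

1. **Step 8.**
   - Closure may be too slow because only the minor E rotamer of the ester can cyclise. Intermolecular addition, 1,5-hydrogen shift from C7-H, attack of the cyclised radical on the neighbouring arene, or modest trans selectivity at C4 could then take over.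
   - The fallback uses known chemistry only and gives up the C4-C5 closure. It sets out from 3, uses 2 once more, and comes back at 22.
   - Commercial 3-(4-hydroxy-3-methoxyphenyl)propanoic acid is silylated (TIPSCl, imidazole; aqueous K2CO3 work-up) to 3-(Ar)propanoic acid F1.
   - F1 acylates 3 (pivaloyl chloride, Et3N, LiCl, THF) to give the N-acyl oxazolidinone F2.
   - Evans alkylation (NaHMDS, tert-butyl bromoacetate, THF, -78 °C) on the face away from the benzyl group gives the (R)-succinate imide F3.
   - LiBH4 (THF, MeOH, 0 °C) releases the auxiliary and gives the hydroxy ester F4, and TFA in CH2Cl2 closes it to (R)-4-(Ar-methyl)oxolan-2-one F5.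
   - The lithium enolate of F5 (LiHMDS, THF, -78 °C) adds to 2 anti to the benzyl group to give the trans aldol lactone F6. Its C7 epimers have to be separated by chromatography, because this aldol is not expected to control C7.
   - The fluoride conditions of step 11 then lead to 22.

2. **Step 10.**
   - Homocoupling and hydrodehalogenation of the β-branched primary iodide may outrun the cross-coupling.
   - The fallback replaces the radical cross-electrophile manifold by a two-electron Negishi coupling. It sets out from 18 and comes back at 21.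
   - Zinc insertion (Zn dust, LiCl, THF, rt to 40 °C) gives the alkylzinc iodide F7.
   - F7 is coupled with 20 under Pd(OAc)2 and SPhos in THF at rt to 50 °C.

3. **Step 11.**
   - Once the para-phenoxide is unmasked while fluoride is present, retro-aldol cleavage or quinone methide formation with loss of C7 integrity may set in.
   - The fallback unmasks in two orthogonal stages. It sets out from 21 and comes back at 22.
   - KHF2 in MeOH at rt, which is selective for aryl silyl ethers, frees the two phenols while C7 stays blocked and gives the TES-protected bisphenol F8.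
   - The TES ether is then removed without base in AcOH/THF/H2O 3:1:1 at rt. Any early loss of TES in the first stage also leads to 22.

**Further compounds**
F1 | step 8 | 3-[3-methoxy-4-(triisopropylsilyloxy)phenyl]propanoic acid | COc1cc(CCC(=O)O)ccc1O[Si](C(C)C)(C(C)C)C(C)C
F2 | step 8 | (S)-4-benzyl-3-[3-(Ar)propanoyl]-1,3-oxazolidin-2-one | COc1cc(CCC(=O)N2C(=O)OC[C@@H]2Cc2ccccc2)ccc1O[Si](C(C)C)(C(C)C)C(C)C
F3 | step 8 | tert-butyl (3R)-3-(Ar-methyl)-4-[(S)-4-benzyl-2-oxo-1,3-oxazolidin-3-yl]-4-oxobutanoate | COc1cc(C[C@H](CC(=O)OC(C)(C)C)C(=O)N2C(=O)OC[C@@H]2Cc2ccccc2)ccc1O[Si](C(C)C)(C(C)C)C(C)C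
F4 | step 8 | tert-butyl (3R)-3-(Ar-methyl)-4-hydroxybutanoate | COc1cc(C[C@H](CC(=O)OC(C)(C)C)CO)ccc1O[Si](C(C)C)(C(C)C)C(C)C
F5 | step 8 | (R)-4-(Ar-methyl)oxolan-2-one | COc1cc(C[C@H]2COC(=O)C2)ccc1O[Si](C(C)C)(C(C)C)C(C)C
F6 | step 8 | (3S,4R)-4-(Ar-methyl)-3-[(S)-hydroxy(Ar)methyl]oxolan-2-one | COc1cc(C[C@H]2COC(=O)[C@@H]2[C@H](O)c2ccc(O[Si](C(C)C)(C(C)C)C(C)C)c(OC)c2)ccc1O[Si](C(C)C)(C(C)C)C(C)C
F7 | step 10 | alkylzinc iodide derived from 18 | I[Zn]C[C@H]1COC(=O)[C@@H]1[C@H](O[Si](CC)(CC)CC)c1ccc(O[Si](C(C)C)(C(C)C)C(C)C)c(OC)c1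
F8 | step 11 | (3S,4R)-4-(4-hydroxy-3-methoxybenzyl)-3-[(S)-(4-hydroxy-3-methoxyphenyl)(triethylsilyloxy)methyl]oxolan-2-one | COc1cc(C[C@H]2COC(=O)[C@@H]2[C@H](O[Si](CC)(CC)CC)c2ccc(O)c(OC)c2)ccc1O
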